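By 0.333 min the beta run holds 31.1% left-handed substrate and the alpha run, at 0.333 min, holds 23.7%, each from a start of 50 percent of the two substrates together.

| flask | left-handed substrate | right-handed substrate | coupling partner | free catalyst | remark |
|---|---|---|---|---|---|
| beta | 0.20 M | 0.20 M | 0.60 M | 0.42 mM | run made earlier |
| alpha | 0.20 M | 0.20 M | 0.60 M | 0.66 mM | run made earlier |
| flask | 0.20 M | 0.20 M | 0.600 M | 0.30 mM |  |

| run | time / min | left-handed product / % | left-handed substrate / % |
|---|---|---|---|
| beta | 0.200 | 11.9 | 37.8 |
| beta | 0.333 | 16.9 | 31.1 |
| beta | 0.417 | 22.7 | 28.1 |
| beta | 0.667 | 30.2 | 20.6 |
| beta | 1.00 | 35.6 | 14.5 |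
| beta | 1.50 | 42.1 | 10.2 |
| beta | 2.50 | 44.8 | 5.1 |
| alpha | 0.333 | 27.1 | 23.7 |
| alpha | 0.667 | 39.5 | 10.3 |
| alpha | 1.00 | 47.2 | 4.2 |
| alpha | 1.33 | 49.9 | 2.8 |
| alpha | 1.50 | 47.4 | 3.1 |
| alpha | 2.00 | 49.6 | 0 |
| alpha | 2.50 | 48.2 | 0 |

(standard deviation of a reading: 1 percentage point)

* apparent order in coupling partner when 10% of the left-handed substrate and right-handed substrate together are converted (percent change of the rate of making left-handed product for one percent more coupling partner charged)
* apparent order in free catalyst when 10% of the left-handed substrate and right-handed substrate together are converted (percent change of the rate of making left-handed product for one percent more free catalyst charged)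

- free catalyst is single-handed; left-handed substrate and right-handed substrate are mirror images of each other, charged as a racemate, each of them at the stated concentration
- steps under discussion: coupling partner + catalyst intermediate B -> free catalyst + right-handed product; coupling partner + catalyst intermediate A -> free catalyst + left-handed product; 2 coupling partner -> self-condensation product; free catalyst + left-handed substrate <-> catalyst intermediate A; free catalyst + right-handed substrate <-> catalyst intermediate B
- no earlier run changes the charge of coupling partner; that part of a forecast is a guess

I have to settle this flask's charge and sampling time, so I take the logarithm of the fall, divide by time and by catalyst charged, and get 56.6 /M/s for beta and 56.6 /M/s for alpha, both readings with a scatter of 1 percentage point. Their mean 56.6 /M/s is my clock constant: the early pseudo-first-order constant of the left-handed substrate per catalyst charged.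

It is an early mean. Over the whole beta run the same reckoning gives 36.2 /M/s, lower, so the curve bends.

For this flask the clock constant gives 1.02 /min. If the conversion is left-handed substrate, 10% comes at 0.219 min, later than the 0.156 min I reckon for beta. I therefore expect a catalyst order above 1. Both runs were charged with 0.60 M of coupling partner, so my partner order stays a guess. So I charge the flask as listed and sample around 0.219 min.

The forecast says 0.5 in coupling partner and 1.03 in free catalyst, reading the late fall as partner loss with “a partial dependence on it”.

The flask gives 1.0 in coupling partner and 1.3 in free catalyst.

    coupling partner + catalyst intermediate B → free catalyst + right-handed product (k = 0.855 /M/s)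
    coupling partner + catalyst intermediate A → free catalyst + left-handed product (k = 27.4 /M/s)
    2 coupling partner → self-condensation product (k = 0.0196 /M/s)
    free catalyst + left-handed substrate ⇌ catalyst intermediate A (K = 20.0 /M, k = 2680 /M/s)
    free catalyst + right-handed substrate ⇌ catalyst intermediate B (K = 1.05 /M, k = 247 /M/s)

Held at 1.02 /min, the flask would keep 33.2% left-handed substrate at 0.400 min, and it holds 34.1%. At 4.00 min the same constant gives 0.845%, and the flask holds 5.93%. Of the turnover up to that time, self-condensation reaches its midpoint at 0.365 min, earlier than the coupling of catalyst intermediate A at 0.655 min, and the flask then has 8.9% of its coupling partner left.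

(The numbers in the tables were generated by integration from invented constants, noise included.)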